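With a small charge of free catalyst, 0.31 mol%, substrate becomes target, and the question in each set-up is how much of that target survives.

| setting | midnight | dawn | summer | south-east | north-east | west | south-west |
|---|---|---|---|---|---|---|---|
| substrate | 0.50 M | 0.34 M | 0.75 M | 0.50 M | 0.50 M (fed, over 6.40 h) | 0.50 M | 0.50 M |
| reagent | 4 equiv | 4 equiv | 4 equiv | 4.00 equiv | 4.00 equiv | 4.00 equiv | 4.00 equiv |
| free catalyst | 0.31 mol% | 0.31 mol% | 0.31 mol% | 0.31 mol% | 0.31 mol% | 0.31 mol% | 0.31 mol% |
| remark | run made earlier | run made earlier | run made earlier | one stirred flow tank at steady state, fed with the mixture as stated, mean residence time 8.0 h | a stirred flask in which substrate is dosed at a steady rate over 6.40 h without added volume, worked up at 8.0 h | a closed flask charged with all of it at once and left for 8.0 h | a single well-mixed tank run continuously and read at steady state, 80.0 h in it on average |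
| time |  |  |  |  | 8.0 h | 8.0 h |  |

| run | time / h | target / % | side product / % |
|---|---|---|---|
| midnight | 0.667 | 4.8 | 0 |
| midnight | 1.33 | 6.6 | 2.2 |
| midnight | 2.00 | 9.0 | 6.4 |
| midnight | 3.00 | 12.7 | 11.8 |
| midnight | 4.00 | 15.1 | 18.0 |
| midnight | 5.00 | 17.5 | 24.1 |
| dawn | 0.667 | 3.9 | 0.5 |
| dawn | 1.00 | 5.2 | 1.4 |
| dawn | 1.33 | 6.5 | 1.9 |
| dawn | 2.50 | 11.6 | 6.2 |
| dawn | 3.00 | 13.0 | 7.3 |
| dawn | 5.00 | 18.4 | 16.7 |
| dawn | 8.00 | 26.3 | 32.3 |
| summer | 1.00 | 5.7 | 2.5 |
| summer | 2.50 | 10.1 | 13.0 |
| summer | 3.00 | 11.1 | 17.7 |
| summer | 5.00 | 15.7 | 34.2 |
| summer | 6.00 | 18.9 | 40.0 |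
| summer | 8.00 | 23.4 | 52.7 |

(readings scatter by 0.5 percentage points)

- percentages count the substrate that a species holds: one side product counts as two
- the stated concentrations are those of everything mixed, before any reaction; amounts are the same in each set-up
- the feed brings no volume worth counting
- the earlier runs were made in a closed, stirred flask

- the set-up with the highest share of target in all that became target or side product, at the outlet or at the end ("none" if the first two lie within 2 percentage points) (south-east / north-east / west / south-west / none)
- share of target in all that became target or side product, at the outlet or at the end, south-east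
- share of target in all that became target or side product, at the outlet or at the end, north-east
- share of target in all that became target or side product, at the outlet or at the end, west
- share of target in all that became target or side product, at the outlet or at the end, south-west

Side product lags behind target and holds two substrate units, which reads as one substrate meeting one target. Let a, p and o be the fractions of the charge held by substrate, target and side product. The midnight run has the charge of all four set-ups, and its rise in o from 3.00 h to 5.00 h, with a and p taken at 4.00 h, gives the loss constant κ = 0.304 h⁻¹, as a reading. In a steady tank of residence time τ, o = 2κapτ, so the share of target depends on the loss number κaτ, a Damköhler number: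

s = 1 / (1 + 2κaτ)

For south-west, τ is 80.0 h and a must be bracketed. A near zero puts the upper bound close to 1. For the lower bound, the make rate (p + o/2) over the last 3.00 h of the dawn and summer runs is read. In dawn it is Gd = 0.0523 h⁻¹ at mean a 0.532. In summer it is 0.0565 h⁻¹ at mean a 0.370, no slower than in dawn. Setting a at that summer value gives a crude floor of 5.26%. But the tank needs about a quarter of that pace, so a lies far lower. Reading the gap between the two rates as scatter the other way gives the make rate g at any a as g = Gd·a/(a + h), with h = 0.0295.

Round one, no loss: g/Gd = 0.239, a = 0.00924, s = 69.0%

Round two, g lowered by the target lost, (1 − s)/(1 + s) = 0.184 per target made: g/Gd = 0.202, a = 0.00745, s = 73.4%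

The reckoned bracket for south-west runs from 69.0% to near 100%, with round two at 73.4% above its lower end.

The forecast gives 34%, 42.5%, 37% and 47% for south-east, north-east, west and south-west, names south-west, calls that tank “sensitive to the saturation constant”, and stands below the bracket.

The flasks give 35.5%, 44.8%, 37.4% and 86.4% in that order; the best is south-west.

    catalyst intermediate B → catalyst intermediate C (k = 0.700 min⁻¹)
    2 catalyst intermediate B → spent catalyst (k = 0.390 M⁻¹ min⁻¹)
    reagent + free catalyst → catalyst intermediate A (k = 0.680 M⁻¹ min⁻¹)
    substrate + target → side product (k = 0.0107 M⁻¹ min⁻¹)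
    catalyst intermediate C → free catalyst + target (k = 1.44 min⁻¹)
    substrate + catalyst intermediate A → catalyst intermediate B (k = 53.6 M⁻¹ min⁻¹)

South-west reaches 86.4%, inside the bracket. In west, with substrate as charged, target has a half-life against this loss of 2.2 h, shorter than the 8.0 h of the run. Turned round with κ, the rule puts a in south-west at 0.00324. In south-east, a is 0.354 and τ is 8.0 h, so the rule gives 36.7%, and that tank holds 35.5%.

Readings and results were generated by integration with made-up constants.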